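The dawn run started richer than the flask, 2.2 M of starting material against 1.5 M, and its open dimer readings fall from first to last.

| setting | dawn | flask |
|---|---|---|
| starting material | 2.2 M | 1.5 M |
| remark | run made earlier |  |
| time |  | 15 d |

dawn run (percent of the starting material charged)

| time / d | open dimer / % | ring / % |
|---|---|---|
| 1.04 | 14.3 | 78.2 |
| 2.50 | 3.0 | 94.2 |
| 3.00 | 2.1 | 97.8 |
| 5.00 | 0 | 99.6 |

(standard deviation of a reading: 1 percentage point)

- in percentages every species weighs as the starting material in it: one open dimer counts as two
- a reading or a percentage of ring counts all its forms, free or not

* time, not beyond 15 d, at which the flask holds most open dimer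
* the amount of open dimer, in percent of the starting material charged, at that time
* the first time at which open dimer reaches 16%, in the same percent

Where does the charge of the dawn run stand late on? I write the balance of starting material: what ring and open dimer do not hold is 7.50% at 1.04 d and 0.100% at 3.00 d. At that later time the open dimer, 2.1%, is more than this remainder, so I read it as the resting state of what is not yet ring.

How fast does it leave? Take the tail rate, the logarithm of the ratio of two late open dimer readings divided by the time between them: 1.07 /d in the dawn run, a half-life of 0.648 d.

Isn't that weak? Yes: the scatter of 1 percentage point is a third of the lower reading, so the rate is rough.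

Does it carry over to the flask? I assume that open dimer leaves by a first-order step, which makes the rate independent of the charge.

And your commitment? The half-life is far shorter than the 15 d allowed, so I expect the open dimer of the flask to fall well inside that time. The tail tells how open dimer leaves, not how it rises, so I name neither a peak time nor a height.

The forecast says 28% at 0.5 d, with 16% crossed at 0.12 d, on these grounds: “Either a direct route to ring exists, or closure slows as ring accumulates”.

The flask peaks at 0.222 d with 22.2% and crosses 16% at 0.0610 d.

    starting material → ring (k = 0.00333 /min)
    starting material + ring ⇌ idle adduct, settled at all times (K = 0.706 /M)
    2 starting material ⇌ open dimer (K = 1.61 /M, k = 0.00113 /M/min)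
    crystals ⇌ ring, rate k4*(cs4 - [ring]) while solid is left; crystals form when [ring] > cs4 (solubility = 0.600 M, k = 0.0169 /min)

Now the tail rate on this flask: from 7.64% of open dimer at 1.50 d it gives 0.0124% at 7.50 d, and the flask holds 0.0183%. The neighbouring flask is the same flask read at 4.0 d. From the same start the reckoning gives 0.527%, and that flask holds 0.629%, a fall of 0.999 /d, slower than the tail rate of 1.07 /d.

(The runs are simulated with made-up constants.)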